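**Compound numbers used throughout:** 1 tectochrysin; 2 its 6,8-dialdehyde; 3 the 5-O-benzyl dialdehyde; 4 2-(benzyloxy)benzyl alcohol; 5 the derived bromide; 6 3-ethoxycyclohex-2-en-1-one; 7 its C6-alkylation product; 8 the allylic alcohol from 7; 9 the 4-substituted cyclohex-2-enone; 10 dilithium bis-aldolate; 11 bis-mesylate; 12 bis-arylidene dienone; 13 bisphenol flavone; 14 penta-O-benzyl flavone; 15 flavan-4-ol; 16 penta-O-benzyl (2S)-flavanone; 17 target.

## Analysis of the target

The target is a (2S)-flavanone: ring A is a fully substituted benzene fused to the dihydropyranone ring C, and ring B is an unsubstituted phenyl group at C2. Ring A carries OH at C5, OMe at C7 and two identical arms at C6 and C8. Each arm is a CH2 bound to a middle phenol ring whose OH is ortho to that CH2 and which carries, para to the OH, a second CH2 leading to a terminal 2-hydroxyphenyl ring. There are thus seven rings, four diarylmethane CH2 links and one stereocentre, C2, so only absolute configuration has to be controlled. That centre is fragile: C2–O1 is the beta C–O bond of an aryl ketone and is also benzylic, so base or strong acid opens ring C to the 2'-hydroxychalcone and recloses it as the racemate, and hydrogenolysis can cleave it. The five phenols are oxidisable and the ortho-hydroxybenzyl units ionise under acid. The difficulty is threefold: a hexasubstituted ring A with two large identical groups at the non-equivalent positions C6 and C8; a fixed pattern on each middle ring (ring A link ortho to OH, terminal-ring link para to OH) that direct hydroxybenzylation does not deliver cleanly; and a labile C2 that must be one enantiomer at the end. The strategy rests on each middle ring, C1(OH)/C2(CH2–ring A)/C4(CH2Ar), being the aromatic tautomer of a 4-substituted 6-arylidenecyclohex-2-enone, so that the CH2 carbons on C6 and C8 can start as aldehyde carbons.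

## Retrosynthetic reasoning

**17 ⇒ 16.** The five free phenols are revealed last by cleaving five O–benzyl bonds of 16 in one neutral hydrogenolysis. A single protecting group type means one final operation, and neutral conditions leave C2 untouched.

**16 ⇒ 14.** The C2–H and C3–H bonds are cut, returning to the flat flavone 14. Setting C2 by catalyst-controlled hydrogenation of C2=C3 means the labile centre exists only in the last two steps and never meets base. Part of the material will be over-reduced at C4 to the flavan-4-ol 15, which is oxidised back in the same operation. The forward step must choose one alkene face and leave benzyl ethers and benzene rings alone.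

**14 ⇒ 13.** Two O–benzyl bonds on the middle phenols are cut. Capping them gives a substrate with no acidic OH for the basic hydrogenation catalyst and makes the later deprotection uniform.

**13 ⇒ 3 + 9 (the central disconnection).** Each middle phenol of 13 is taken back to its non-aromatic tautomer, the bis-arylidene dienone 12. The exocyclic C=C bonds are then taken back through the bis-mesylate 11 to the bis-aldolate 10, and the two bonds between the ring A benzylic carbons and the middle rings are cut by retro-aldol. This leaves dialdehyde 3 and two molecules of enone 9.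

- The cut is made here because the ring A positions C6 and C8 are nucleophilic and easy to formylate, and because the enone already fixes where OH and the second CH2Ar sit on the future phenol.
- Both arms are made in one two-directional operation, with no ring A versus middle-ring regiochemistry left open.
- The forward reaction needs a flavone rather than a flavanone, since only the flavone lacks a stereocentre and an enolisable CH2 next to the ketone.
- One point needs care: the flavone is not inert to a lithium amide (C3–H can be removed, C2 is a conjugate acceptor). The enolate of 9 must therefore be preformed with a slight deficit of base.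
- Dehydration of the aldol is not spontaneous, so the aldolate is activated as a sulfonate before the base-induced elimination and isomerisation.

**3 ⇒ 2 ⇒ 1.** The O–benzyl bond at C5 is cut first; the free 5-OH of 2 would otherwise be deprotonated by the enolate and deactivate the neighbouring aldehyde. The two C–CHO bonds of 2 are then cut. C6 and C8 are the only free positions of ring A in tectochrysin 1, each activated by three oxygens, so a double electrophilic formylation has no positional choice to make.

**9 ⇒ 7 ⇒ 5 + 6; 5 ⇒ 4.** Enone 9 comes from 7 by carbonyl transposition (reduction to 8, then hydrolysis), which moves the side chain from the alpha-prime carbon of a vinylogous ester to C4 of the enone. The C–C bond of 7 between ring and side chain is cut to give the enolate of 6 and bromide 5, made from alcohol 4. Buying the terminal ring with its oxygen already ortho to the CH2 avoids any ortho/para issue on that ring.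

## Alternatives that were turned down

**Alternative 1: boron-templated closure onto the terminal rings.**
- Disconnection: the two bonds between the distal benzylic carbons and the terminal hydroxyphenyl rings.
- Forward key step: the dialdehyde A2, (2S)-6,8-bis(2-acetoxy-5-formylbenzyl)-5-hydroxy-7-methoxyflavanone, is heated with the parent hydroxyarene and an arylboronic acid. Boron ties the phenol oxygen to the aldehyde oxygen, the ortho carbon attacks the formyl carbon, and two 1,3,2-benzodioxaborin rings close to give A1. The benzylic C–O bonds are reduced away afterwards and the acetates removed.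
- For: ortho attack is enforced by the template, and the terminal ring comes from the simplest possible building block without a protecting group.
- Against: A2 already contains both arms on ring A and the C2 centre, so the key step addresses the easiest bonds of the molecule. The templating conditions (acid catalysis, heat, water removal) expose a free 5-OH flavanone to ring C opening and racemisation. The 5-OH/C4=O chelate competes for boron. The later reductive removal of two benzylic oxygens must spare the aryl ketone, and the acetates must come off without base reaching C2.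
- Comparison: on ortho selectivity at the terminal ring it is as good as the chosen route, which instead buys that pattern in 4. The chosen route additionally solves the ring A junctions and the middle-ring pattern in its key step, and needs no reductive deoxygenation.

**Alternative 2: Friedel–Crafts closure of ring C.**
- Disconnection: the C4–C4a bond.
- Forward key step: the (S)-3-aryloxy-3-phenylpropanoic acid A4 is activated and acylates the single free ring carbon to give the tetra-O-benzyl flavanone A3; hydrogenolysis follows.
- For: the site of closure is unambiguous. The stereocentre derives from a beta-hydroxy ester made by a cheap and very dependable asymmetric ketone reduction. On this point it is stronger than a late, specialised hydrogenation of a large substrate.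
- Against: forming the aryl ether of A4 means substituting a secondary benzylic alcohol with a di-ortho-substituted phenol, which invites elimination to the cinnamate and partial ionisation. Under acylating acid, A4 can lose its electron-rich phenoxide by beta-elimination or ionise at the benzylic C–O bond, eroding the configuration. Benzyl ethers are acid-labile and the middle rings are competing acylation sites. The fully substituted phenol with both arms still has to be built first, so the hard bonds are not addressed and the route is longer.
- Comparison: the chosen route gives up the cheap source of chirality but keeps C2 away from every acidic and basic step by creating it second to last.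

**Alternative 3: two-directional Negishi benzylation.**
- Disconnection: the two aryl–CH2 bonds between the middle rings and the distal benzylic carbons.
- Forward key step: the dibromide A6, (2S)-5-acetoxy-6,8-bis(2-acetoxy-5-bromobenzyl)-7-methoxyflavanone, couples twice with 2-(benzyloxy)benzylzinc chloride A7 under a zerovalent palladium catalyst to give A5.
- For: aryl bromide/benzylzinc coupling is neutral, tolerant of ketone, esters and the C2 centre, and highly convergent. Taken alone, this key step is more certain than the chosen one.
- Against: A6 must already carry both bromo-hydroxybenzyl arms on a chiral flavanone. Installing them by hydroxybenzylation is exactly the unsolved problem (C6 versus C8, mono versus bis, O versus C) and is done on the labile flavanone. Three acetates must later be removed by base or acid next to C2, and a second deprotection type is needed.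
- Comparison: the chosen route accepts a less certain key step in exchange for forming the proximal bonds with no positional ambiguity, carrying the distal CH2Ar in from 9, and using one protecting group throughout.

Key step: step 6

**Assumption:** the (R,R) enantiomer of the carbene precursor SINpEt·HBF4 (1,3-bis[1-(naphthalen-1-yl)ethyl]-4,5-dihydroimidazolium tetrafluoroborate) is taken to be the one that gives the (2S) product in step 8. If the sense of induction on this substrate is the opposite, the (S,S) ligand is used and nothing else changes.

**Remark:** compounds 7 to 12 are racemic or mixtures of stereoisomers; none of their stereocentres reaches the target.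

## Route

Step 1
Reactants: 1 tectochrysin (5-hydroxy-7-methoxyflavone)
Product: 2 5-hydroxy-7-methoxy-4-oxo-2-phenyl-4H-chromene-6,8-dicarbaldehyde
Conditions: hexamethylenetetramine (excess), TFA, 90 °C; then aq. HCl, 60 °C
Reagents that add atoms: hexamethylenetetramine, C1N2CN3CN1CN(C2)C3; water, O
Why: Duff formylation: iminium ions from protonated hexamethylenetetramine attack C6 and C8, the only free positions of ring A, each ortho or para to three oxygens; the benzylamines are oxidised by internal hydride transfer and aqueous acid releases the aldehydes. TFA as solvent makes the reagent strong enough for the second substitution on the already deactivated ring.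

Step 2
Reactants: 2 5-hydroxy-7-methoxy-4-oxo-2-phenyl-4H-chromene-6,8-dicarbaldehyde
Product: 3 5-(benzyloxy)-7-methoxy-4-oxo-2-phenyl-4H-chromene-6,8-dicarbaldehyde
Conditions: BnBr, K2CO3, DMF, 60 °C
Reagents that add atoms: benzyl bromide, BrCc1ccccc1
Why: Williamson ether synthesis; the chelated 5-OH is acidified by the neighbouring formyl group, and warm DMF is enough to break the hydrogen bond and alkylate it. Nothing else in the molecule reacts with carbonate base.

Step 3
Reactants: 4 2-(benzyloxy)benzyl alcohol
Product: 5 2-(benzyloxy)benzyl bromide
Conditions: PBr3, Et2O, 0 °C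
Reagents that add atoms: phosphorus tribromide, BrP(Br)Br
Why: Conversion of a primary benzylic alcohol into the bromide through its phosphite ester (SN2 by bromide); the aryl benzyl ether is inert.

Step 4
Reactants: 5 2-(benzyloxy)benzyl bromide; 6 3-ethoxycyclohex-2-en-1-one
Product: 7 rac-6-[2-(benzyloxy)benzyl]-3-ethoxycyclohex-2-en-1-one
Conditions: LDA (LiN(i-Pr)2), THF, −78 °C; then 5, −78 °C to rt
Reagents that add atoms: none
Why: Stork–Danheiser alkylation: the lithium amide removes the C6 (alpha-prime) hydrogen of the vinylogous ester under kinetic control and the enolate is alkylated by the reactive benzylic bromide. The new stereocentre forms as a racemate and is destroyed in step 6.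

Step 5
Reactants: 7 rac-6-[2-(benzyloxy)benzyl]-3-ethoxycyclohex-2-en-1-one
Product: 9 rac-4-[2-(benzyloxy)benzyl]cyclohex-2-en-1-one, via allylic alcohol 8 (not isolated)
Conditions: LiAlH4, Et2O, 0 °C; then 1 M HCl, THF, rt
Reagents that add atoms: water, O
Why: Second half of the Stork–Danheiser carbonyl transposition: 1,2-reduction gives the 3-ethoxy allylic alcohol 8, and aqueous acid hydrolyses the enol ether and eliminates water. The carbonyl moves to the former C3 and the side chain ends at C4 of the new enone.

Step 6
Reactants: 3 5-(benzyloxy)-7-methoxy-4-oxo-2-phenyl-4H-chromene-6,8-dicarbaldehyde; 9 rac-4-[2-(benzyloxy)benzyl]cyclohex-2-en-1-one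
Product: 13 5-(benzyloxy)-6,8-bis{5-[2-(benzyloxy)benzyl]-2-hydroxybenzyl}-7-methoxyflavone, via dilithium bis-aldolate 10 (not isolated), via bis-mesylate 11 (not isolated), via bis-arylidene dienone 12 (not isolated)
Conditions: 9 (2.3 equiv), LDA (2.2 equiv), THF, −78 °C; then 3, −78 °C; MsCl (2.5 equiv), −78 to 0 °C; KOt-Bu (6 equiv), THF, 0 °C to rt; AcOH quench
Reagents that add atoms: none
Why: Kinetic deprotonation of 9 at C6 (alpha-prime) gives the cross-conjugated lithium dienolate, which adds through a closed six-membered transition state to each non-enolisable formyl group of 3 to give 10; the closest known reaction type is the directed aldol condensation of cyclohex-2-enone enolates with aryl aldehydes followed by isoaromatisation of 6-arylidenecyclohex-2-enones to 2-benzylphenols. MsCl turns both aldolates into leaving groups (11), which blocks retro-aldol, and KOt-Bu then effects E1cB elimination to the bis-dienone 12. The same base removes the gamma hydrogen at C4 of each dienone and, through the doubly allylic C5 position, hydrogen is passed to the exocyclic carbon, so the exocyclic C=C moves into the ring and the phenoxide forms irreversibly. No ring is closed; two existing six-membered carbocycles are aromatised. No stereocentre survives: the C4 centre of racemic 9 and the aldol centres of 10 and 11 become sp2 or CH2, so all diastereomers converge on one product. The selectivity needed is C–C bond formation at a carbon next to the carbonyl of 9 and not at C4; kinetic enolisation secures attack at C6, and even attack at C2 would lead to the same 2-benzyl-4-substituted phenol, because C2 and C6 are both ortho to C1 and meta to C4. Chemoselectivity for the aldehydes over the flavone (C3 deprotonation, addition at C2) rests on the preformed enolate with no free amide base, on the low temperature, and on the 5-O-benzyl ether, which removes the only acidic OH.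

Step 7
Reactants: 13 5-(benzyloxy)-6,8-bis{5-[2-(benzyloxy)benzyl]-2-hydroxybenzyl}-7-methoxyflavone
Product: 14 5-(benzyloxy)-6,8-bis{2-(benzyloxy)-5-[2-(benzyloxy)benzyl]benzyl}-7-methoxyflavone
Conditions: BnBr, K2CO3, DMF, rt
Reagents that add atoms: benzyl bromide, BrCc1ccccc1
Why: Williamson ether synthesis on the two new phenols; it keeps acidic OH groups away from the basic ruthenium carbene catalyst of step 8 and makes the substrate soluble in hydrocarbon solvent.

Step 8
Reactants: 14 5-(benzyloxy)-6,8-bis{2-(benzyloxy)-5-[2-(benzyloxy)benzyl]benzyl}-7-methoxyflavone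
Product: 16 (2S)-5-(benzyloxy)-6,8-bis{2-(benzyloxy)-5-[2-(benzyloxy)benzyl]benzyl}-7-methoxy-2-phenylchroman-4-one, via flavan-4-ol 15 (not isolated)
Conditions: [Ru(cod)(2-methylallyl)2] (5 mol%), (R,R)-SINpEt·HBF4 (10 mol%), KOt-Bu (12 mol%), hexane, 70 °C (catalyst formation); 14, H2 (100 bar), toluene, rt; then Dess–Martin periodinane, CH2Cl2, rt
Reagents that add atoms: none
Why: Ruthenium N-heterocyclic carbene catalysed asymmetric hydrogenation of a flavone: the chiral bis(carbene)ruthenium complex adds H2 to one face of C2=C3 and sets C2 as (S) under catalyst control. The portion reduced further at C4 to the cis flavan-4-ol 15 is returned to the ketone by Dess–Martin oxidation, which does not touch C2; benzyl ethers and benzene rings are not reduced by this homogeneous catalyst at room temperature.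

Step 9
Reactants: 16 (2S)-5-(benzyloxy)-6,8-bis{2-(benzyloxy)-5-[2-(benzyloxy)benzyl]benzyl}-7-methoxy-2-phenylchroman-4-one
Product: 17 5''-(2''''-hydroxybenzyl)uvarinol, (2S)-5-hydroxy-6,8-bis{2-hydroxy-5-[(2-hydroxyphenyl)methyl]benzyl}-7-methoxy-2-phenylchroman-4-one
Conditions: H2 (1 atm), Pd/C (10%), EtOAc/MeOH, rt
Reagents that add atoms: none
Why: Hydrogenolysis of five aryl benzyl ethers over Pd/C under neutral conditions; with no acid or base present the C2 centre keeps its configuration. The reaction is stopped at complete debenzylation, before the benzylic C2–O1 bond or the chelated ketone is attacked.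

## Compound list

1 | tectochrysin (5-hydroxy-7-methoxyflavone) | COc1cc(O)c2c(c1)OC(c1ccccc1)=CC2=O | starting material
2 | 5-hydroxy-7-methoxy-4-oxo-2-phenyl-4H-chromene-6,8-dicarbaldehyde | COc1c(C=O)c(O)c2c(c1C=O)OC(c1ccccc1)=CC2=O | intermediate
3 | 5-(benzyloxy)-7-methoxy-4-oxo-2-phenyl-4H-chromene-6,8-dicarbaldehyde | COc1c(C=O)c(OCc2ccccc2)c2c(c1C=O)OC(c1ccccc1)=CC2=O | intermediate
4 | 2-(benzyloxy)benzyl alcohol | OCc1ccccc1OCc1ccccc1 | starting material
5 | 2-(benzyloxy)benzyl bromide | BrCc1ccccc1OCc1ccccc1 | intermediate
6 | 3-ethoxycyclohex-2-en-1-one | CCOC1=CC(=O)CCC1 | starting material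
7 | rac-6-[2-(benzyloxy)benzyl]-3-ethoxycyclohex-2-en-1-one | CCOC1=CC(=O)C(Cc2ccccc2OCc2ccccc2)CC1 | intermediate
8 | 6-[2-(benzyloxy)benzyl]-3-ethoxycyclohex-2-en-1-ol (racemic, mixture of diastereomers; not isolated) | CCOC1=CC(O)C(Cc2ccccc2OCc2ccccc2)CC1 | intermediate
9 | rac-4-[2-(benzyloxy)benzyl]cyclohex-2-en-1-one | O=C1C=CC(Cc2ccccc2OCc2ccccc2)CC1 | intermediate
10 | dilithium salt of 5-(benzyloxy)-6,8-bis({5-[2-(benzyloxy)benzyl]-2-oxocyclohex-3-en-1-yl}(hydroxy)methyl)-7-methoxyflavone (mixture of stereoisomers; not isolated) | COc1c(C([O-])C3CC(Cc4ccccc4OCc4ccccc4)C=CC3=O)c(OCc3ccccc3)c2c(c1C([O-])C1CC(Cc3ccccc3OCc3ccccc3)C=CC1=O)OC(c1ccccc1)=CC2=O.[Li+].[Li+] | intermediate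
11 | 5-(benzyloxy)-6,8-bis({5-[2-(benzyloxy)benzyl]-2-oxocyclohex-3-en-1-yl}[(methylsulfonyl)oxy]methyl)-7-methoxyflavone (mixture of stereoisomers; not isolated) | COc1c(C(OS(C)(=O)=O)C3CC(Cc4ccccc4OCc4ccccc4)C=CC3=O)c(OCc3ccccc3)c2c(c1C(OS(C)(=O)=O)C1CC(Cc3ccccc3OCc3ccccc3)C=CC1=O)OC(c1ccccc1)=CC2=O | intermediate
12 | 5-(benzyloxy)-6,8-bis({5-[2-(benzyloxy)benzyl]-2-oxocyclohex-3-en-1-ylidene}methyl)-7-methoxyflavone (E alkenes expected, geometry and ring C4 configuration immaterial; not isolated) | COc1c(C=C3CC(Cc4ccccc4OCc4ccccc4)C=CC3=O)c(OCc3ccccc3)c2c(c1C=C1CC(Cc3ccccc3OCc3ccccc3)C=CC1=O)OC(c1ccccc1)=CC2=O | intermediate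
13 | 5-(benzyloxy)-6,8-bis{5-[2-(benzyloxy)benzyl]-2-hydroxybenzyl}-7-methoxyflavone | COc1c(Cc2cc(Cc3ccccc3OCc3ccccc3)ccc2O)c(OCc2ccccc2)c2c(c1Cc1cc(Cc3ccccc3OCc3ccccc3)ccc1O)OC(c1ccccc1)=CC2=O | intermediate
14 | 5-(benzyloxy)-6,8-bis{2-(benzyloxy)-5-[2-(benzyloxy)benzyl]benzyl}-7-methoxyflavone | COc1c(Cc2cc(Cc3ccccc3OCc3ccccc3)ccc2OCc2ccccc2)c(OCc2ccccc2)c2c(c1Cc1cc(Cc3ccccc3OCc3ccccc3)ccc1OCc1ccccc1)OC(c1ccccc1)=CC2=O | intermediate
15 | (2S,4S)-5-(benzyloxy)-6,8-bis{2-(benzyloxy)-5-[2-(benzyloxy)benzyl]benzyl}-7-methoxy-2-phenylchroman-4-ol (cis isomer expected; the C4 configuration is erased by the oxidation; not isolated) | COc1c(Cc2cc(Cc3ccccc3OCc3ccccc3)ccc2OCc2ccccc2)c(OCc2ccccc2)c2c(c1Cc1cc(Cc3ccccc3OCc3ccccc3)ccc1OCc1ccccc1)O[C@H](c1ccccc1)C[C@@H]2O | intermediate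
16 | (2S)-5-(benzyloxy)-6,8-bis{2-(benzyloxy)-5-[2-(benzyloxy)benzyl]benzyl}-7-methoxy-2-phenylchroman-4-one | COc1c(Cc2cc(Cc3ccccc3OCc3ccccc3)ccc2OCc2ccccc2)c(OCc2ccccc2)c2c(c1Cc1cc(Cc3ccccc3OCc3ccccc3)ccc1OCc1ccccc1)O[C@H](c1ccccc1)CC2=O | intermediate
17 | 5''-(2''''-hydroxybenzyl)uvarinol, (2S)-5-hydroxy-6,8-bis{2-hydroxy-5-[(2-hydroxyphenyl)methyl]benzyl}-7-methoxy-2-phenylchroman-4-one | COc1c(Cc2cc(Cc3ccccc3O)ccc2O)c(O)c2c(c1Cc1cc(Cc3ccccc3O)ccc1O)O[C@H](c1ccccc1)CC2=O | target

## Step count and least certain steps

Total step count: 9. Longest linear sequence: 7 (steps 3, 4, 5, 6, 7, 8, 9, from 4 to 17); the branch from 1 joins at step 6 after 2 steps.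

**Step 6 (key step).** Most likely to go wrong:
- incomplete second addition at the more hindered formyl group;
- reversal of the aldol before the leaving group is in place;
- attack of the strong base on the pyranone ring (C3 deprotonation or opening at C2) during the isomerisation.

Fallback: the sequence is taken apart and moved away from strong base. It sets out from 3 and 9. Enone 9 is converted (LDA, Me3SiCl, THF, −78 °C) into its kinetic silyl dienol ether, {[4-(2-(benzyloxy)benzyl)cyclohexa-1,5-dien-1-yl]oxy}trimethylsilane F1. A Mukaiyama aldol addition of F1 to 3 (BF3·OEt2, CH2Cl2, −78 °C) gives the bis(beta-hydroxy ketone), 5-(benzyloxy)-6,8-bis({5-[2-(benzyloxy)benzyl]-2-oxocyclohex-3-en-1-yl}(hydroxy)methyl)-7-methoxyflavone F2. F2 is dehydrated with MsCl/Et3N and then DBU to the dienone 12, which is now isolated. 12 is isomerised with catalytic RhCl3·3H2O in hot ethanol, where a rhodium hydride walks the exocyclic C=C into the ring under neutral conditions. The fallback comes back to the route at 13.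

**Step 8.** Most likely to go wrong: insufficient facial selectivity, since the heavily substituted ring A and the peri 5-benzyloxy group may disturb how the flavone sits on the chiral catalyst. Fallback: resolution instead of catalyst-controlled face selection. It sets out from 16 of insufficient enantiomeric purity. This is subjected to asymmetric transfer hydrogenation (RuCl(p-cymene)(TsDPEN) in the enantiomeric form that reduces the (2R) ketone faster, HCO2H/Et3N). The unwanted enantiomer is converted into (2R,4R)-5-(benzyloxy)-6,8-bis{2-(benzyloxy)-5-[2-(benzyloxy)benzyl]benzyl}-7-methoxy-2-phenylchroman-4-ol F3, which is separated by chromatography. The recovered ketone is enriched 16, where the fallback rejoins the route.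

**Step 1.** Most likely to go wrong: formylation stopping after the first aldehyde, because the ring is then strongly deactivated. Fallback: halogenation and cross-coupling in place of electrophilic formylation. It sets out from 1 and rejoins at 3, bypassing 2.
- 1 is dibrominated (NBS, DMF) to 6,8-dibromo-5-hydroxy-7-methoxyflavone F4.
- F4 is benzylated (BnBr, K2CO3, DMF) to 5-(benzyloxy)-6,8-dibromo-7-methoxyflavone F5.
- F5 is vinylated twice by Suzuki–Miyaura coupling (potassium vinyltrifluoroborate, Pd(OAc)2, SPhos, K2CO3, dioxane/water, 90 °C) to 5-(benzyloxy)-7-methoxy-6,8-divinylflavone F6.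
- The two electron-rich vinyl groups of F6 are cleaved (OsO4 cat., NaIO4, 2,6-lutidine, dioxane/water) in preference to the electron-poor C2=C3 bond, giving 3.

**Step 9.** Most likely to go wrong: reductive cleavage of the benzylic C2–O1 bond, or reduction of the C4 carbonyl, before the last hindered benzyl ether has gone. Fallback: non-reductive Lewis acid debenzylation from 16 with BCl3 and pentamethylbenzene as cation scavenger (CH2Cl2, −78 °C), which leaves the methyl ether at this temperature and gives 17 directly. It passes through no new compound (F0).

## Further compounds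

F1 | step 6 | {[4-(2-(benzyloxy)benzyl)cyclohexa-1,5-dien-1-yl]oxy}trimethylsilane (racemic) | C[Si](C)(C)OC1=CCC(Cc2ccccc2OCc2ccccc2)C=C1
F2 | step 6 | 5-(benzyloxy)-6,8-bis({5-[2-(benzyloxy)benzyl]-2-oxocyclohex-3-en-1-yl}(hydroxy)methyl)-7-methoxyflavone (mixture of stereoisomers) | COc1c(C(O)C3CC(Cc4ccccc4OCc4ccccc4)C=CC3=O)c(OCc3ccccc3)c2c(c1C(O)C1CC(Cc3ccccc3OCc3ccccc3)C=CC1=O)OC(c1ccccc1)=CC2=O
F3 | step 8 | (2R,4R)-5-(benzyloxy)-6,8-bis{2-(benzyloxy)-5-[2-(benzyloxy)benzyl]benzyl}-7-methoxy-2-phenylchroman-4-ol | COc1c(Cc2cc(Cc3ccccc3OCc3ccccc3)ccc2OCc2ccccc2)c(OCc2ccccc2)c2c(c1Cc1cc(Cc3ccccc3OCc3ccccc3)ccc1OCc1ccccc1)O[C@@H](c1ccccc1)C[C@H]2O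
F4 | step 1 | 6,8-dibromo-5-hydroxy-7-methoxyflavone | COc1c(Br)c(O)c2c(c1Br)OC(c1ccccc1)=CC2=O
F5 | step 1 | 5-(benzyloxy)-6,8-dibromo-7-methoxyflavone | COc1c(Br)c(OCc2ccccc2)c2c(c1Br)OC(c1ccccc1)=CC2=O
F6 | step 1 | 5-(benzyloxy)-7-methoxy-6,8-divinylflavone | COc1c(C=C)c(OCc2ccccc2)c2c(c1C=C)OC(c1ccccc1)=CC2=O
F0 | step 9 | none | none
A1 | alternative 1 | (2S)-6,8-bis[2-acetoxy-5-(2-phenyl-4H-1,3,2-benzodioxaborin-4-yl)benzyl]-5-hydroxy-7-methoxyflavanone (dioxaborin C4 centres unassigned) | COc1c(Cc2cc(C3OB(c4ccccc4)Oc4ccccc34)ccc2OC(C)=O)c(O)c2c(c1Cc1cc(C3OB(c4ccccc4)Oc4ccccc34)ccc1OC(C)=O)O[C@H](c1ccccc1)CC2=O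
A2 | alternative 1 | (2S)-6,8-bis(2-acetoxy-5-formylbenzyl)-5-hydroxy-7-methoxyflavanone | COc1c(Cc2cc(C=O)ccc2OC(C)=O)c(O)c2c(c1Cc1cc(C=O)ccc1OC(C)=O)O[C@H](c1ccccc1)CC2=O
A3 | alternative 2 | (2S)-6,8-bis{2-(benzyloxy)-5-[2-(benzyloxy)benzyl]benzyl}-5-hydroxy-7-methoxyflavanone | COc1c(Cc2cc(Cc3ccccc3OCc3ccccc3)ccc2OCc2ccccc2)c(O)c2c(c1Cc1cc(Cc3ccccc3OCc3ccccc3)ccc1OCc1ccccc1)O[C@H](c1ccccc1)CC2=O
A4 | alternative 2 | (3S)-3-(2,4-bis{2-(benzyloxy)-5-[2-(benzyloxy)benzyl]benzyl}-5-hydroxy-3-methoxyphenoxy)-3-phenylpropanoic acid | O=C(O)C[C@@H](c1ccccc1)Oc1cc(O)c(Cc2cc(Cc3ccccc3OCc3ccccc3)ccc2OCc2ccccc2)c(OC)c1Cc1cc(Cc2ccccc2OCc2ccccc2)ccc1OCc1ccccc1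
A5 | alternative 3 | (2S)-5-acetoxy-6,8-bis{2-acetoxy-5-[2-(benzyloxy)benzyl]benzyl}-7-methoxyflavanone | COc1c(Cc2cc(Cc3ccccc3OCc3ccccc3)ccc2OC(C)=O)c(OC(C)=O)c2c(c1Cc1cc(Cc3ccccc3OCc3ccccc3)ccc1OC(C)=O)O[C@H](c1ccccc1)CC2=O
A6 | alternative 3 | (2S)-5-acetoxy-6,8-bis(2-acetoxy-5-bromobenzyl)-7-methoxyflavanone | COc1c(Cc2cc(Br)ccc2OC(C)=O)c(OC(C)=O)c2c(c1Cc1cc(Br)ccc1OC(C)=O)O[C@H](c1ccccc1)CC2=O
A7 | alternative 3 | 2-(benzyloxy)benzylzinc chloride | Cl[Zn]Cc1ccccc1OCc1ccccc1
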